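## The problem

Target 23 is a benzoic acid with four ring substituents: the carboxyl group on C1, a free hydroxyl on C2, a methoxy group on C4 and, on C6, a saturated 2-acetoxytridecyl chain (side-chain carbons C1'–C13'). No rings are fused; the task is to place three contiguous substituents (C2, C1, C6) correctly and to attach a thirteen-carbon chain through its C1' methylene. The two ring oxygens are meta to each other as in a resorcinol but end up different (OH on C2, OMe on C4), so they must either be introduced differently or a symmetric precursor must be desymmetrised late. The only stereocentre is C2' (R), a carbinol carbon flanked by two methylene groups. Nothing else in the molecule can control it, and its two carbon neighbours are so alike that reagent control needs a precursor in which they are made electronically different. Three things are fragile: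

- the secondary acetate, which excludes hydroxide, alkoxide and hydride once it is in place;
- a free C2' hydroxyl facing any ester of the C1 carboxyl, which closes to a 3,4-dihydroisocoumarin, so the hydroxyl must be acylated while the carboxyl carries a mask that leaves under neutral conditions;
- the electron-rich salicylic acid, which is liable to decarboxylation and ring halogenation under strongly acidic or oxidising treatment.

The feature that invites the key step is that C1 and C6 are adjacent, each bears a carbon substituent (an acyl carbon on C1, a methylene leading to a carbonyl-derived carbon on C6), and C1 is flanked on its other side by the C2 oxygen. This is the pattern left when a 3-alkoxyaryne spanning C1–C6 inserts into the C–C bond of a malonate. The C4 oxygen sits meta to both new bonds and can ride through as the second methoxy group of a symmetric 3,5-dimethoxyarene.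

## Retrosynthesis

**Acetate and carboxyl mask (23 ⇐ 22 ⇐ 21).** The O–benzyl bonds of ester and aryl ether and the O–acetyl bond are cut. A methyl ester was rejected because its removal would also remove the acetate; two benzyl groups fall together by hydrogenolysis, which leaves acetate, acid and phenol untouched. Benzylating the phenol as well keeps it out of the acylation. The forward steps ask only that acetylation of the C2' hydroxyl in 21 be faster than its attack on the hindered benzyl ester.

**Lactone as the storage form (21 ⇐ 20 ⇐ 19 ⇐ 18).** The open hydroxy ester 21 is traced to lactone 19 by reconnecting the C2' oxygen to the carboxyl carbon. Since the hydroxyl would find the ester anyway, the closure is accepted and used: the lactone protects both functions through the middle of the route. Its carbonyl, peri to the C8 oxygen (C2 of the target), provides the chelate that lets one methyl ether of 18 be removed selectively, which is how the symmetric dimethoxy ring is desymmetrised. The forward opening must go by acyl–oxygen cleavage, so that C2' is not touched, and the dianion 20 must be alkylated before any acid is added.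

**The stereocentre (18 ⇐ 17 ⇐ 16 ⇐ 15).** The C2'–H bond is cut back to a ketone. A saturated benzyl undecyl ketone offers a chemical catalyst almost nothing to read, so the undecyl side is carried as an alkyne: in ynone 15 the carbonyl lies between an sp carbon and an sp3 arylmethyl carbon, the substrate class for which asymmetric transfer hydrogenation is dependable. Saturating the triple bond of 16 then gives 17, which lactonises to 18. The precursor has no stereocentre; the reduction must set it and the hydrogenation must not erode it.

**Chain attachment (15 ⇐ 12 + 13, through 14).** The C2'–C3' bond is cut between the acyl carbon and the alkyne. Acylating acetylide 14 with the N-methoxy-N-methylamide 12 is preferred to adding 14 to an aldehyde and re-oxidising: an alkoxide next to the benzoate would lactonise at once and block the oxidation. Undec-1-yne 13 supplies eleven of the thirteen chain carbons in one piece.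

**Differentiating the two esters (12 ⇐ 11).** Only the acyl substituent changes. Diester 11 has one unhindered aliphatic ester and one benzoate flanked by two ortho substituents, so the forward amidation needs no protecting group, only the inherent rate difference.

**Key disconnection (11 ⇐ 10 + 9, 10 ⇐ 8).** The C6–CH2 and C1–C(=O) bonds are cut together, which returns the ring to aryne 10 and the side arms to dimethyl malonate 9. Cutting only one of these bonds (a cross-coupling at C6, or a carboxylation at C1) would need a pre-functionalised, unsymmetrical arene. The double cut needs only the silylaryl triflate 8, and the position of its methoxy group determines which new bond goes where. The simplification is large: a contiguously trisubstituted arene becomes a symmetric dioxygenated ring plus a bulk diester.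

**Aryne precursor (8 ⇐ 7 ⇐ 6 ⇐ 5, 4, 3 ⇐ 2 ⇐ 1).** The O–S bond and the C–Si bond are cut. Silicon is placed by directed metalation of carbamate 2, transiently N-silylated as 3, on the carbon that lies between the carbamate and a methoxy group (aryllithium 4, then 5 and 6). The carbamate is then exchanged for the triflate through phenol 7. The sequence starts from 3,5-dimethoxyphenol 1, whose symmetry makes the two ortho positions equivalent.

## Roads not taken

**Alternative 1:** The cut runs through the ring: bond C1–C6 is opened and the arene is unravelled to the open-chain diketo-dioxinone A2, which already carries the chiral silyloxy chain. In the forward sense a mild base lets the nucleophilic carbon of the dioxinone add to the far ketone; loss of water and enolisation then give the acetonide-masked salicylate A1 with a free C4 hydroxyl.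
- Merits: the two ring oxygens arrive differentiated, so no selective demethylation is needed. The stereocentre is made in an aliphatic fragment before the ring exists, so no late enantioselective reduction is required. In both respects this road is better than the chosen one.
- Weak points: A2 is a masked 1,3,5-tricarbonyl compound with a β-silyloxy group. It needs several dienolate acylations to assemble, and the base that triggers aromatisation can also cause other cyclisations or β-elimination of the silyloxy group. After A1 the chain oxygen must be desilylated and acetylated beside an activated salicylate, which is at least as prone to close to the dihydroisocoumarin as an ester. The acetonide must finally be opened to a free acid without saponifying the acetate, so the end game is no shorter than steps 10–12.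
- Comparison: against the built-in oxygen differentiation of A1, the chosen plan sets a regiodefined two-bond construction on a purchasable ring, intermediates without a reactive polycarbonyl chain, and one chelation-controlled demethylation (step 9).

**Alternative 2:** Ring bonds C1–C2 and C5–C6 are cut, so the arene comes from a cycloaddition between the chiral ynoate A4, which already holds the acetate and the stereocentre, and the trioxygenated silyloxydiene A5. On heating, the unsubstituted terminus of A5 bonds to the chain-bearing alkyne carbon and its ketene-acetal terminus to the ester-bearing carbon. The adduct aromatises by losing an alkoxy group, and A3 results: the benzyl ester of 23, one hydrogenolysis from the target.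
- Merits: this is the most convergent road. The C2' oxygen is acetylated before the carboxyl is ever attached to a ring, so the lactone trap never opens, and no protecting-group exchange is needed. If the cycloaddition works it is clearly shorter than twelve steps.
- Weak points: an internal ynoate with a β-alkyl substituent is a sluggish dienophile and needs prolonged heating, while A5 is sensitive to heat and adventitious acid and can be consumed first. The adduct can aromatise by losing either the alkoxy or the silyloxy group, so the C2 oxygen may emerge partly as its methyl ether and bring a demethylation back. The homopropargylic acetate of A4 must survive the thermal conditions without isomerisation.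
- Comparison: Alternative 2 is shorter and more elegant on paper. The chosen plan offers in exchange a ring-forming pattern fixed by a room-temperature step of established regiochemistry, and later steps that each have close counterparts. The cost is about four extra steps and a lactone detour.

**Alternative 3:** Four ring bonds are cut in one cascade, back to the 3-substituted cyclobutenone A7 and methoxyacetylene A8. Heating opens A7 to a vinylketene, which adds to A8; ring opening, 6π-electrocyclisation and tautomerisation then give the resorcinol monoether A6.
- Merits: the 1,3,5-pattern is unambiguous, the free hydroxyl of A6 is the future C2 hydroxyl and the methoxy group the future C4 substituent, and the stereocentre travels as a silyl ether.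
- Weak points: A6 has no carboxyl carbon. C1 must still be introduced between the hydroxyl and the side chain, in competition with the position flanked by both oxygens and the one para to the hydroxyl; the aryne insertion settles this regiochemical question by construction. A8 is volatile and unstable, A7 needs several steps with the chiral chain in place, and the acetate and acid end game remains.
- Comparison: the only advantage over the chosen plan is that no demethylation is needed. In step count and risk this road is inferior: it builds at some cost a ring that can be bought and leaves the hardest C–C bond to the end.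

Key step: step 4

## Route

Assumption: transfer hydrogenation of ynone 15 with the (S,S)-configured Ru–TsDPEN catalyst (TsDPEN = N-tosyl-1,2-diphenylethane-1,2-diamine) is taken to follow the sense known for simple alkynyl ketones, the alkynyl group playing the part of the aryl group of acetophenone. This gives the (S)-propargylic alcohol 16. The descriptor becomes (R) on saturation only because the CIP ranks of the two carbon substituents swap.

Step 1
Reactants: 1 3,5-dimethoxyphenol
Product: 2 3,5-dimethoxyphenyl N-(propan-2-yl)carbamate
Conditions: i-PrNCO, Et3N (cat.), CH2Cl2, rt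
Reagents that add atoms: isopropyl isocyanate, CC(C)N=C=O
Why: Base-catalysed addition of a phenol to an isocyanate (carbamoylation); the N-monoalkyl carbamate is a strong ortho director once N-silylated and can later be removed without reduction or strong base.

Step 2
Reactants: 2 3,5-dimethoxyphenyl N-(propan-2-yl)carbamate
Product: 6 3,5-dimethoxy-2-(trimethylsilyl)phenyl N-(propan-2-yl)carbamate, via N-silyl carbamate 3 (not isolated), via aryllithium 4 (not isolated), via bis-silyl carbamate 5 (not isolated)
Conditions: TBSOTf, TMEDA, Et2O, 0 °C to rt; n-BuLi, TMEDA, −78 °C; TMSCl, −78 °C to rt; aq NaHSO4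
Reagents that add atoms: chlorotrimethylsilane, C[Si](C)(C)Cl; for the intermediates only: tert-butyldimethylsilyl trifluoromethanesulfonate, CC(C)(C)[Si](C)(C)OS(=O)(=O)C(F)(F)F (silicon on nitrogen in 3, 4 and 5, lost on work-up) and n-butyllithium, [Li]CCCC (lithium in 4)
Why: Directed ortho-metalation: transient N-silylation masks the N–H, the O-carbamate and the neighbouring methoxy group cooperate to place lithium on the carbon between them, and the chlorosilane quench gives the aryl silane, the N–Si bond being hydrolysed on acidic work-up. The low temperature is chosen to suppress the anionic ortho-Fries shift of the carbamoyl group.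

Step 3
Reactants: 6 3,5-dimethoxy-2-(trimethylsilyl)phenyl N-(propan-2-yl)carbamate
Product: 8 3,5-dimethoxy-2-(trimethylsilyl)phenyl trifluoromethanesulfonate, via silylphenol 7 (not isolated)
Conditions: DBU, Et2NH, MeCN, 40 °C; then PhNTf2, rt
Reagents that add atoms: N-phenylbis(trifluoromethanesulfonimide), O=S(=O)(N(c1ccccc1)S(=O)(=O)C(F)(F)F)C(F)(F)F
Why: The amidine base removes the carbamate N–H and the aryloxide is expelled with isopropyl isocyanate (E1cB elimination), which diethylamine scavenges as a urea; the phenoxide 7 is then O-sulfonylated by the triflimide in the same flask, so the hindered ortho-silyl phenol need not be isolated.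

Step 4
Reactants: 8 3,5-dimethoxy-2-(trimethylsilyl)phenyl trifluoromethanesulfonate; 9 dimethyl malonate
Product: 11 methyl 2,4-dimethoxy-6-(2-methoxy-2-oxoethyl)benzoate, via 3,5-dimethoxybenzyne 10 (not isolated)
Conditions: KF, 18-crown-6, THF, rt
Reagents that add atoms: none
Why: Fluoride attacks silicon in 8 and the ortho triflate leaves, releasing aryne 10 by 1,2-elimination. The malonate anion, formed first by fluoride and then by proton transfer from 9 to the product enolate, adds to the aryne carbon remote from the flanking methoxy group (the future C6); in a 3-alkoxyaryne that carbon is the more distorted toward linearity and the more electrophilic, and attack there leaves the carbanion on the carbon next to the inductively withdrawing oxygen (the future C1). The aryl anion then attacks an ester carbonyl of the adjacent malonate unit in a 4-exo-trig closure to a benzocyclobutenoxide that is only transient: fragmentation of the strained ring breaks the original malonate C–C bond and leaves the aryl ester on C1 and the arylacetate enolate on C6. The net change is insertion of the aryne into a C–C σ bond (acyl-alkylation), which forms the C6–CH2 and C1–CO2Me bonds in one operation; no ring is retained and no stereocentre is made. The closest known reaction is the fluoride-induced insertion of arynes into the C–C bond of malonates and β-keto esters to give homophthalates. The step needs regioselectivity, which the methoxy group beside the triple bond secures, and it needs acyl transfer to outrun protonation of the aryl anion, which the intramolecular attack, the aprotic medium and the slow release of aryne from sparingly soluble KF should favour.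

Step 5
Reactants: 11 methyl 2,4-dimethoxy-6-(2-methoxy-2-oxoethyl)benzoate
Product: 12 methyl 2,4-dimethoxy-6-{2-[methoxy(methyl)amino]-2-oxoethyl}benzoate
Conditions: MeNHOMe·HCl, i-PrMgCl, THF, −20 to 0 °C
Reagents that add atoms: N,O-dimethylhydroxylamine hydrochloride, CNOC.Cl
Why: Direct ester aminolysis by the chloromagnesium amide of N,O-dimethylhydroxylamine (Weinreb amide formation); the aliphatic ester should react, while the benzoate, flanked by two ortho substituents and twisted out of the ring plane, should be left alone.

Step 6
Reactants: 12 methyl 2,4-dimethoxy-6-{2-[methoxy(methyl)amino]-2-oxoethyl}benzoate; 13 undec-1-yne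
Product: 15 methyl 2,4-dimethoxy-6-(2-oxotridec-3-yn-1-yl)benzoate, via lithium undec-1-ynide 14 (not isolated)
Conditions: 13, n-BuLi, THF, −78 °C; then 12, −78 to 0 °C; aq NH4Cl
Reagents that add atoms: n-butyllithium, [Li]CCCC (lithium in 14 only)
Why: Acylation of a lithium acetylide by a Weinreb amide; the chelated tetrahedral adduct persists until the quench, so neither over-addition nor base-induced isomerisation of the ynone is expected, and the hindered benzoate should not compete at low temperature.

Step 7
Reactants: 15 methyl 2,4-dimethoxy-6-(2-oxotridec-3-yn-1-yl)benzoate
Product: 16 methyl 2-[(2S)-2-hydroxytridec-3-yn-1-yl]-4,6-dimethoxybenzoate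
Conditions: Ru[(S,S)-TsDPEN](p-cymene) (cat.), i-PrOH, rt
Reagents that add atoms: none
Why: Noyori asymmetric transfer hydrogenation of an α,β-acetylenic ketone; the catalyst distinguishes the alkynyl π-substituent from the sp3 arylmethyl group, and the (S,S)-ligand should deliver hydride to the face that gives the (S)-carbinol, which is the stereocentre of the target. The base-free 16-electron amido complex is used so that the benzylic ynone is not exposed to alkoxide; any lactone formed from 16 at this stage would converge in step 8.

Step 8
Reactants: 16 methyl 2-[(2S)-2-hydroxytridec-3-yn-1-yl]-4,6-dimethoxybenzoate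
Product: 18 (3R)-6,8-dimethoxy-3-undecyl-3,4-dihydro-1H-isochromen-1-one, via hydroxy ester 17 (not isolated)
Conditions: H2 (1 atm), Pt/C, EtOAc, rt; filter; p-TsOH·H2O (cat.), toluene, 80 °C
Reagents that add atoms: none
Why: Heterogeneous hydrogenation of the alkyne to the alkane, on platinum instead of palladium to limit allylic-alcohol isomerisation and C–O hydrogenolysis at the carbinol; acid-catalysed intramolecular transesterification then closes the six-membered lactone with loss of methanol. The carbinol C–O bond is not touched, and the centre becomes (R) by CIP re-ranking only.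

Step 9
Reactants: 18 (3R)-6,8-dimethoxy-3-undecyl-3,4-dihydro-1H-isochromen-1-one
Product: 19 (3R)-8-hydroxy-6-methoxy-3-undecyl-3,4-dihydro-1H-isochromen-1-one
Conditions: BCl3, CH2Cl2, −78 to 0 °C; aq NaHCO3
Reagents that add atoms: none
Why: Chelation-controlled aryl methyl ether cleavage: BCl3 binds the lactone carbonyl and the peri C8 methoxy oxygen in a six-membered chelate and chloride removes that methyl group only, the C6 methoxy group having no such assistance.

Step 10
Reactants: 19 (3R)-8-hydroxy-6-methoxy-3-undecyl-3,4-dihydro-1H-isochromen-1-one
Product: 21 benzyl 2-(benzyloxy)-6-[(2R)-2-hydroxytridecyl]-4-methoxybenzoate, via dipotassium salt 20 (not isolated)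
Conditions: KOH, 1,4-dioxane–H2O, 80 °C; evaporate; BnBr, DMF, rt
Reagents that add atoms: potassium hydroxide, [K+].[OH-] (one carboxyl oxygen; potassium in 20 only); benzyl bromide, BrCc1ccccc1
Why: Lactone saponification by acyl–oxygen cleavage, which retains C2', gives the phenoxide carboxylate 20, and O-alkylation of both anions with benzyl bromide in a dipolar aprotic solvent traps the open form before any acid is added. The secondary hydroxyl is not alkylated without a strong base, and the ester formed is shielded by two ortho substituents.

Step 11
Reactants: 21 benzyl 2-(benzyloxy)-6-[(2R)-2-hydroxytridecyl]-4-methoxybenzoate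
Product: 22 benzyl 6-[(2R)-2-(acetyloxy)tridecyl]-2-(benzyloxy)-4-methoxybenzoate
Conditions: Ac2O, pyridine, DMAP (cat.), CH2Cl2, 0 °C to rt
Reagents that add atoms: acetic anhydride, CC(=O)OC(C)=O
Why: DMAP-catalysed acylation of a secondary alcohol; acyl transfer from the N-acetylpyridinium ion should be much faster than attack of the neutral hydroxyl on the doubly ortho-substituted benzyl ester.

Step 12
Reactants: 22 benzyl 6-[(2R)-2-(acetyloxy)tridecyl]-2-(benzyloxy)-4-methoxybenzoate
Product: 23 6-[(2R)-2-(acetyloxy)tridecyl]-2-hydroxy-4-methoxybenzoic acid
Conditions: H2 (1 atm), Pd/C, EtOAc, rt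
Reagents that add atoms: none
Why: Hydrogenolysis of the benzyl ester and the benzyl aryl ether on palladium frees acid and phenol under neutral conditions, so the secondary acetate is kept; a non-nucleophilic solvent avoids transesterification.

## Compound list

1 | 3,5-dimethoxyphenol | COc1cc(O)cc(OC)c1 | starting material
2 | 3,5-dimethoxyphenyl N-(propan-2-yl)carbamate | COc1cc(OC)cc(OC(=O)NC(C)C)c1 | intermediate
3 | 3,5-dimethoxyphenyl N-(tert-butyldimethylsilyl)-N-(propan-2-yl)carbamate | COc1cc(OC)cc(OC(=O)N(C(C)C)[Si](C)(C)C(C)(C)C)c1 | intermediate
4 | [2-({(tert-butyldimethylsilyl)(propan-2-yl)carbamoyl}oxy)-4,6-dimethoxyphenyl]lithium | [Li]c1c(OC)cc(OC)cc1OC(=O)N(C(C)C)[Si](C)(C)C(C)(C)C | intermediate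
5 | 3,5-dimethoxy-2-(trimethylsilyl)phenyl N-(tert-butyldimethylsilyl)-N-(propan-2-yl)carbamate | COc1cc(OC)c([Si](C)(C)C)c(OC(=O)N(C(C)C)[Si](C)(C)C(C)(C)C)c1 | intermediate
6 | 3,5-dimethoxy-2-(trimethylsilyl)phenyl N-(propan-2-yl)carbamate | COc1cc(OC)c([Si](C)(C)C)c(OC(=O)NC(C)C)c1 | intermediate
7 | 3,5-dimethoxy-2-(trimethylsilyl)phenol (present as its amidinium phenoxide) | COc1cc(OC)c([Si](C)(C)C)c(O)c1 | intermediate
8 | 3,5-dimethoxy-2-(trimethylsilyl)phenyl trifluoromethanesulfonate | COc1cc(OC)c([Si](C)(C)C)c(OS(=O)(=O)C(F)(F)F)c1 | intermediate
9 | dimethyl malonate | COC(=O)CC(=O)OC | starting material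
10 | 3,5-dimethoxybenzyne (3,5-dimethoxy-1,2-didehydrobenzene) | COC1=CC(OC)=CC#C1 | intermediate
11 | methyl 2,4-dimethoxy-6-(2-methoxy-2-oxoethyl)benzoate | COC(=O)Cc1cc(OC)cc(OC)c1C(=O)OC | intermediate
12 | methyl 2,4-dimethoxy-6-{2-[methoxy(methyl)amino]-2-oxoethyl}benzoate | CON(C)C(=O)Cc1cc(OC)cc(OC)c1C(=O)OC | intermediate
13 | undec-1-yne | CCCCCCCCCC#C | starting material
14 | lithium undec-1-yn-1-ide | [Li]C#CCCCCCCCCC | intermediate
15 | methyl 2,4-dimethoxy-6-(2-oxotridec-3-yn-1-yl)benzoate | CCCCCCCCCC#CC(=O)Cc1cc(OC)cc(OC)c1C(=O)OC | intermediate
16 | methyl 2-[(2S)-2-hydroxytridec-3-yn-1-yl]-4,6-dimethoxybenzoate | CCCCCCCCCC#C[C@@H](O)Cc1cc(OC)cc(OC)c1C(=O)OC | intermediate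
17 | methyl 2-[(2R)-2-hydroxytridecyl]-4,6-dimethoxybenzoate | CCCCCCCCCCC[C@@H](O)Cc1cc(OC)cc(OC)c1C(=O)OC | intermediate
18 | (3R)-6,8-dimethoxy-3-undecyl-3,4-dihydro-1H-isochromen-1-one | CCCCCCCCCCC[C@@H]1Cc2cc(OC)cc(OC)c2C(=O)O1 | intermediate
19 | (3R)-8-hydroxy-6-methoxy-3-undecyl-3,4-dihydro-1H-isochromen-1-one | CCCCCCCCCCC[C@@H]1Cc2cc(OC)cc(O)c2C(=O)O1 | intermediate
20 | dipotassium 2-[(2R)-2-hydroxytridecyl]-4-methoxy-6-oxidobenzoate | CCCCCCCCCCC[C@@H](O)Cc1cc(OC)cc([O-])c1C(=O)[O-].[K+].[K+] | intermediate
21 | benzyl 2-(benzyloxy)-6-[(2R)-2-hydroxytridecyl]-4-methoxybenzoate | CCCCCCCCCCC[C@H](Cc1cc(OC)cc(OCc2ccccc2)c1C(=O)OCc1ccccc1)O | intermediate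
22 | benzyl 6-[(2R)-2-(acetyloxy)tridecyl]-2-(benzyloxy)-4-methoxybenzoate | CCCCCCCCCCC[C@H](Cc1cc(OC)cc(OCc2ccccc2)c1C(=O)OCc1ccccc1)OC(C)=O | intermediate
23 | 6-[(2R)-2-(acetyloxy)tridecyl]-2-hydroxy-4-methoxybenzoic acid (CNP0269024.1) | CCCCCCCCCCC[C@H](Cc1cc(OC)cc(O)c1C(=O)O)OC(C)=O | target

## Step count and risks

Total: 12 steps. Longest linear sequence: 12 steps, from 1 to 23; compounds 9 and 13 are bought and enter directly.

**Step 4 (key step).** The aryl anion may be protonated before the acyl group migrates, which gives plain α-arylation of the malonate. The product enolate may also be arylated by further aryne. Regiocontrol would suffer if addition at the carbon next to the methoxy group competes.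

Fallback, from 2 back to 11: the same two bonds are made one at a time by cross-coupling chemistry.
- Carbamate 2 is N-silylated and lithiated as in step 2 (3, then 4), but aryllithium 4 is quenched with methyl chloroformate. This gives methyl 2-({(tert-butyldimethylsilyl)(propan-2-yl)carbamoyl}oxy)-4,6-dimethoxybenzoate F1, which loses silicon on the acidic work-up to give methyl 2,4-dimethoxy-6-{[(propan-2-yl)carbamoyl]oxy}benzoate F2.
- DBU and Et2NH then free methyl 2-hydroxy-4,6-dimethoxybenzoate F3, which is triflated in the same flask with PhNTf2 to methyl 2,4-dimethoxy-6-{[(trifluoromethyl)sulfonyl]oxy}benzoate F4.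
- Palladium-catalysed α-arylation of dimethyl malonate 9 with F4 (Pd(OAc)2, P(t-Bu)3, K3PO4, toluene, heat) gives dimethyl 2-[3,5-dimethoxy-2-(methoxycarbonyl)phenyl]propanedioate F5.
- Krapcho demethoxycarbonylation (LiCl, wet DMSO, heat) returns the route to 11.

**Step 7.** Facial discrimination may be poorer than for simple ynones because the sp3 substituent is a bulky, ortho-disubstituted arylmethyl group. Enolisation of the benzylic ynone may also slow the catalyst or lead to isomerisation.

Fallback, from 12 back to 17: amide 12 is treated with undecylmagnesium bromide (THF, 0 °C) to give the saturated ketone methyl 2,4-dimethoxy-6-(2-oxotridecyl)benzoate F6. This is reduced with an (R)-selective ketoreductase chosen from a commercial panel (NADPH recycled with glucose and glucose dehydrogenase, buffer with DMSO cosolvent). The resulting hydroxy ester 17 is lactonised as in the second half of step 8 to 18.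

**Step 10.** The lactone may re-close by intramolecular transesterification while the phenoxide is still being alkylated, or the opening may stall because the phenoxide deactivates the lactone carbonyl.

Fallback, from 19 back to 23: the carboxyl carbon is kept at a lower oxidation level while the acetate is installed. It takes six operations in place of three.
- LiAlH4 (THF) reduces 19 to 2-(hydroxymethyl)-3-[(2R)-2-hydroxytridecyl]-5-methoxyphenol F7.
- 2,2-Dimethoxypropane with PPTS ties the phenol and the benzylic hydroxyl together as (2R)-1-(7-methoxy-2,2-dimethyl-4H-1,3-benzodioxin-5-yl)tridecan-2-ol F8.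
- Ac2O, pyridine and DMAP give (2R)-1-(7-methoxy-2,2-dimethyl-4H-1,3-benzodioxin-5-yl)tridecan-2-yl acetate F9.
- Aqueous acetic acid removes the acetonide to give (2R)-1-[3-hydroxy-2-(hydroxymethyl)-5-methoxyphenyl]tridecan-2-yl acetate F10.
- MnO2 oxidises the benzylic alcohol to (2R)-1-(2-formyl-3-hydroxy-5-methoxyphenyl)tridecan-2-yl acetate F11.
- Pinnick oxidation (NaClO2, NaH2PO4, 2-methylbut-2-ene, aqueous t-BuOH) gives 23.

**Step 2.** Metalation may occur at the wrong site, between the two methoxy groups, or the carbamoyl group may migrate to carbon (anionic ortho-Fries shift) before the chlorosilane is added.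

Fallback, from 1 back to 7 and 8: silicon is delivered intramolecularly from oxygen.
- Ortho-selective monobromination of 1 (NBS, catalytic i-Pr2NH, CH2Cl2, with removal of any para isomer) gives 2-bromo-3,5-dimethoxyphenol F12.
- Hexamethyldisilazane converts it into (2-bromo-3,5-dimethoxyphenoxy)trimethylsilane F13.
- Bromine–lithium exchange with n-BuLi at −78 °C triggers a 1,3 O-to-C silyl shift (retro-Brook rearrangement) that gives 7 as its lithium phenoxide. This is triflated in the same flask with Tf2O to 8.

## Further compounds

F1 | step 4 | methyl 2-({(tert-butyldimethylsilyl)(propan-2-yl)carbamoyl}oxy)-4,6-dimethoxybenzoate | COC(=O)c1c(OC)cc(OC)cc1OC(=O)N(C(C)C)[Si](C)(C)C(C)(C)C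
F2 | step 4 | methyl 2,4-dimethoxy-6-{[(propan-2-yl)carbamoyl]oxy}benzoate | COC(=O)c1c(OC)cc(OC)cc1OC(=O)NC(C)C
F3 | step 4 | methyl 2-hydroxy-4,6-dimethoxybenzoate | COC(=O)c1c(OC)cc(OC)cc1O
F4 | step 4 | methyl 2,4-dimethoxy-6-{[(trifluoromethyl)sulfonyl]oxy}benzoate | COC(=O)c1c(OC)cc(OC)cc1OS(=O)(=O)C(F)(F)F
F5 | step 4 | dimethyl 2-[3,5-dimethoxy-2-(methoxycarbonyl)phenyl]propanedioate | COC(=O)C(C(=O)OC)c1cc(OC)cc(OC)c1C(=O)OC
F6 | step 7 | methyl 2,4-dimethoxy-6-(2-oxotridecyl)benzoate | CCCCCCCCCCCC(=O)Cc1cc(OC)cc(OC)c1C(=O)OC
F7 | step 10 | 2-(hydroxymethyl)-3-[(2R)-2-hydroxytridecyl]-5-methoxyphenol | CCCCCCCCCCC[C@@H](O)Cc1cc(OC)cc(O)c1CO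
F8 | step 10 | (2R)-1-(7-methoxy-2,2-dimethyl-4H-1,3-benzodioxin-5-yl)tridecan-2-ol | CCCCCCCCCCC[C@@H](O)Cc1cc(OC)cc2OC(C)(C)OCc12
F9 | step 10 | (2R)-1-(7-methoxy-2,2-dimethyl-4H-1,3-benzodioxin-5-yl)tridecan-2-yl acetate | CCCCCCCCCCC[C@@H](OC(C)=O)Cc1cc(OC)cc2OC(C)(C)OCc12
F10 | step 10 | (2R)-1-[3-hydroxy-2-(hydroxymethyl)-5-methoxyphenyl]tridecan-2-yl acetate | CCCCCCCCCCC[C@@H](OC(C)=O)Cc1cc(OC)cc(O)c1CO
F11 | step 10 | (2R)-1-(2-formyl-3-hydroxy-5-methoxyphenyl)tridecan-2-yl acetate | CCCCCCCCCCC[C@@H](OC(C)=O)Cc1cc(OC)cc(O)c1C=O
F12 | step 2 | 2-bromo-3,5-dimethoxyphenol | COc1cc(O)c(Br)c(OC)c1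
F13 | step 2 | (2-bromo-3,5-dimethoxyphenoxy)trimethylsilane | COc1cc(O[Si](C)(C)C)c(Br)c(OC)c1
A1 | alternative 1 | 5-[(2R)-2-(tert-butyldimethylsilyloxy)tridecyl]-7-hydroxy-2,2-dimethyl-4H-1,3-benzodioxin-4-one | CC1(C)OC(=O)c2c(C[C@H](O[Si](C)(C)C(C)(C)C)CCCCCCCCCCC)cc(O)cc2O1
A2 | alternative 1 | 6-[(6R)-6-(tert-butyldimethylsilyloxy)-2,4-dioxoheptadecyl]-2,2-dimethyl-4H-1,3-dioxin-4-one | CC1(C)OC(=O)C=C(CC(=O)CC(=O)C[C@H](O[Si](C)(C)C(C)(C)C)CCCCCCCCCCC)O1
A3 | alternative 2 | benzyl 6-[(2R)-2-(acetyloxy)tridecyl]-2-hydroxy-4-methoxybenzoate | CCCCCCCCCCC[C@H](Cc1cc(OC)cc(O)c1C(=O)OCc1ccccc1)OC(C)=O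
A4 | alternative 2 | benzyl (5R)-5-(acetyloxy)hexadec-2-ynoate | CCCCCCCCCCC[C@H](CC#CC(=O)OCc1ccccc1)OC(C)=O
A5 | alternative 2 | 1,3-dimethoxy-1-(trimethylsilyloxy)buta-1,3-diene | COC(=CC(=C)OC)O[Si](C)(C)C
A6 | alternative 3 | 3-methoxy-5-[(2R)-2-(tert-butyldimethylsilyloxy)tridecyl]phenol | COc1cc(O)cc(C[C@H](O[Si](C)(C)C(C)(C)C)CCCCCCCCCCC)c1
A7 | alternative 3 | 3-[(2R)-2-(tert-butyldimethylsilyloxy)tridecyl]cyclobut-2-en-1-one | O=C1C=C(C[C@H](O[Si](C)(C)C(C)(C)C)CCCCCCCCCCC)C1
A8 | alternative 3 | methoxyacetylene (methoxyethyne) | COC#C
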